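Z is what I count, and G and Z add up to about the charge, so Z is the G that has reacted. I follow one molecule of Q and ask its chance of ending as a Z.

common to all: G 0.050 M

| flask | Q | remark | time |
|---|---|---|---|
| blue | 1.4 equiv | run made earlier |  |
| violet | 1.6 equiv | run made earlier |  |
| north-east | 1.10 equiv |  | 4.0 h |
| south | 2.10 equiv |  | 4.0 h |

| run | time / h | G / % | Z / % |
|---|---|---|---|
| blue | 0.250 | 59.2 | 40.5 |
| blue | 0.417 | 52.5 | 47.8 |
| blue | 0.833 | 45.2 | 54.8 |
| blue | 1.33 | 42.0 | 57.5 |
| blue | 3.00 | 39.3 | 60.9 |
| violet | 0.250 | 55.9 | 44.1 |
| violet | 0.417 | 47.9 | 52.2 |
| violet | 0.833 | 39.6 | 59.5 |
| violet | 1.33 | 37.7 | 62.0 |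
| violet | 3.00 | 34.6 | 66.3 |

(readings scatter by 0.5 percentage points)

- part of the G that has reacted at the end, north-east
- part of the G that has reacted at the end, south
- what raising the equivalents of Q from its lowest to its highest value here does to the part of the G that has reacted (changes below 5 percentage points count as none) (no change / it rises / it falls)

At the last readings 60.7 % of the G has reacted in blue and 65.4 % in violet. The average chance in blue, reacted fraction over equivalents of Q, is 0.434. The marginal chance, the extra fraction of G reacted per extra equivalent of Q, reads 0.235, lower than the average, with a scatter of 0.0354. So I take the curve to bend over.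

If it keeps bending, taking Q from blue costs between the two chances per equivalent, which puts north-east between 47.7 % and 53.7 %. On the same assumption I put south above violet's 65.4 % and below 85.8 %, violet's average chance held. Holding the marginal chance tightens south to 77.1 %, give or take 1.8 percentage points. I neglect the extra hour after the last reading, but that is a risk: blue's last interval, longer than this hour, moved G by 2.7 points. The rise from north-east to south is about 23 points, above the margin.

The forecast, reading “an activity that decays with time”, gives 52 % and 77 %, inside my ranges, and its trend is: it rises.

North-east gives 51.9 % and south 78.7 %, so the part of G that has reacted behaves thus: it rises, by 27 points.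

    G + Q → E + Z (k = 1.00 /M/min)
    Q + E ⇌ L, settled at all times (K = 11000 /M)
    2 Q → X (k = 0.280 /M/min)

Between north-east and south the marginal chance comes out at 0.268, against my 0.235. A further flask, north-east's recipe with 2.80 equiv of Q, reaches 89.5 %, so beyond south the chance falls to 0.154. Neither north-east nor south has come to rest. In north-east free Q, the limiting reagent, is 0.60 % of its charge at 4.0 h, below the 48 % of G left. Yet at 40.0 h north-east stands at 63.8 % and south at 89.0 %, a marginal chance of 0.253.

The numbers in the tables come from a simulation for substances that don't exist, and the scatter is random.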